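Start from the south-west run: within the scatter of its readings its cZ falls along a straight line, at 0.00278 M h⁻¹ up to 8.00 h and 0.00262 M h⁻¹ up to 30.0 h. Take the second figure as the feed rate, the Z dissolved per litre per hour, and treat it as a zero-order step.

| flask | Z | remark | time |
|---|---|---|---|
| south-west | 0.25 M | run made earlier |  |
| flask | 0.50 M |  | 6.0 d |

- south-west (time / h: Q / %, X / %, Z / %): 8.00: 0, 6.4, 91.1; 15.0: 2.8, 10.9, 82.8; 20.0: 6.4, 10.2, 78.7; 30.0: 9.9, 14.4, 68.6

(scatter of a reading: 1 percentage point)

- Z is a solid; its amount is given per volume of the solution
- at the start none of Z is in solution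
- X is what Z becomes in solution
- X means what is dissolved; the solid is not counted in it

1. the Q standing at 6.0 d, as a percentage of the Z charged
2. concentration of X in solution at 6.0 d, in percent of saturation

Turn the charge first. Assume the feed per litre does not depend on the solid charged. Raise cZ to 0.50 M, and the percentage lost by 30.0 h falls to 15.7%, half of the south-west reading.

Turn the time next. Over 6.0 d the feed takes 0.377 M from this flask, so reckon Z at 24.6%.

Now bring in Q. Between 15.0 h and 30.0 h of the south-west run, Q gained 0.500 per unit of Z lost, a rough reading given the scatter. Drawn back from the last reading, that line meets zero Q at 0.0290 M of Z lost. Multiply the slope by the Z lost beyond this delay, and reckon 34.8% of Q in the flask. The two feed figures of the south-west run agree within the scatter, so give saturation no number of your own.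

The forecast, which differs from this reckoning on Q, gives 47% of Q and 12% of saturation, and it reads the south-west run thus: “The Z loss fits first-order kinetics”.

The flask gives 34.0% of Q and 16.5% of saturation. Z stands at 27.0% there, against 24.6% reckoned from the feed of 0.00262 M h⁻¹.

    X ⇌ Q (K = 6.00, k = 1.30 × 10⁻⁵ s⁻¹)
    X ⇌ J (K = 2.70, k = 1.00 × 10⁻⁶ s⁻¹)
    Z ⇌ X, rate k3*(cs3 - [X]) while solid is left; crystals form when [X] > cs3 (solubility = 0.310 M, k = 2.60 × 10⁻⁶ s⁻¹)
    X ⇌ G (K = 25.0, k = 6.50 × 10⁻⁶ s⁻¹)

Run the same reckoning on the neighbour flask, with the same charge left until 40 h. The feed takes 0.105 M of Z, which leaves 79.0%, and that neighbour flask holds 78.7%. The slope and the delay give 7.58% of Q, and that neighbour flask holds 8.53%.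

The readings were computed with constants of no real substance, and the scatter is random.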